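## Retrosynthetic overview

1. The arene is made last. The formyl hydroquinone comes from the formyl-p-quinone, which comes from a [4+2]/aromatisation of a C11-alkynal with 2,5-bis(trimethylsilyloxy)furan. No phenol protecting groups are needed.
2. The C8 carbinol and the CHO carbon come from a C9-propargyl cis-decalone (MeLi on the ketone, then DMF on the acetylide, in one flask).
3. The C9–C11 bond comes from propargylation of a regiodefined C8=C9 enolate, released from a bicyclic enol acetate.
4. Rings A and B form together, A then B in one cascade. An acyclic (Z)-dienyne plus AcOH undergoes a proton-initiated, alkyne-terminated bicyclisation, and the Z-alkene gives the cis ring fusion.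
5. The (Z)-dienyne comes from nerol and 1-(trimethylsilyl)propyne.

**Assumption:** the SMILES is read literally. In drimane numbering (used throughout) it encodes 5R,8R,9R,10S. H-5 and CH3-10 are therefore cis, so the target is a cis-decalin, the 5-epimer of the usual trans-drimane series. The antipode of the chiral acid in step 3 is picked by a test run so that the enol acetate is (4aR,8aS).

## Route

**Step 1**
Reactants: 1 nerol
Product: 2 neryl bromide
Conditions: PBr3 (0.4 equiv), Et2O, −10 °C; used crude
Reagents that add atoms: phosphorus tribromide, BrP(Br)Br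
Why: SN2-type bromination of the primary allylic alcohol through its phosphite ester at low temperature keeps the Z-alkene; no stereocentre is formed.

**Step 2**
Reactants: 2 neryl bromide; 3 1-(trimethylsilyl)propyne
Product: 6 (Z)-6,10-dimethylundeca-5,9-dien-1-yne, via lithiated silylpropyne 4 (not isolated), via silyl dienyne 5 (not isolated)
Conditions: 3, n-BuLi, THF, −78 to −20 °C; 2, −78 °C to rt; then MeOH, K2CO3 (cat.), rt
Reagents that add atoms: 1-(trimethylsilyl)propyne (3), CC#C[Si](C)(C)C
Why: Propargylic lithiation and SN2 alkylation at the primary allylic carbon (the silyl group suppresses the allenyl pathway and the Z-geometry is untouched), followed by methanolysis of the alkynyl–Si bond.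

**Step 3 (key step)**
Reactants: 6 (Z)-6,10-dimethylundeca-5,9-dien-1-yne
Product: 7 (4aR,8aS)-5,5,8a-trimethyl-3,4,4a,5,6,7,8,8a-octahydronaphthalen-2-yl acetate (cis-fused)
Conditions: confined chiral imidodiphosphorimidate (IDPi) Brønsted acid (5 mol %), AcOH (3 equiv), (CF3)3COH–CH2Cl2, −20 °C
Reagents that add atoms: acetic acid, CC(=O)O
Why: Proposed new method: the confined acid protonates the terminal isopropylidene of 6 held in a chair–chair fold; C4+ adds to C5 while the terminal alkyne carbon C9 adds to C10 on the opposite face of the Z-alkene (Stork–Eschenmoser anti addition, so H-5 and CH3-10 end up cis, and the catalyst pocket fixes 5R,10S); 6-endo attack avoids a primary vinyl cation, and AcOH captures the incipient C8 vinyl cation and returns the proton, which locks the enol double bond at C8=C9; the closest known reaction types are the confined-acid catalysed asymmetric polyene cyclisation of homofarnesol-type trienes and the Johnson alkyne-terminated cationic polyene cyclisation.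

**Step 4**
Reactants: 7 enol acetate; 8 propargyl bromide
Product: 10 (1R,4aR,8aS)-5,5,8a-trimethyl-1-(prop-2-yn-1-yl)octahydronaphthalen-2(1H)-one, via lithium enolate 9 (not isolated)
Conditions: MeLi (2.1 equiv), DME, 0 °C; DMPU, 8 (3 equiv), −78 to −30 °C; H2O quench
Reagents that add atoms: propargyl bromide (8), C#CCBr
Why: Enol acetate cleavage with MeLi (House method) releases the C8=C9 lithium enolate without regiochemical scrambling, and the SN2 alkylation follows the stereoelectronically preferred axial path at C9 on the face anti to the pseudo-axial C1 methylene of the cis-decalin (syn to CH3-10 and H-5), which sets 9R.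

**Step 5**
Reactants: 10 propargyl ketone
Product: 13 4-[(1R,2R,4aR,8aS)-2-hydroxy-2,5,5,8a-tetramethyldecahydronaphthalen-1-yl]but-2-ynal, via dilithio alkoxide acetylide 11 (not isolated), via lithium hemiaminalate 12 (not isolated)
Conditions: MeLi (3.5 equiv), Et2O–THF, −78 to 0 °C; DMF, 0 °C; inverse quench into cold 1 M HCl
Reagents that add atoms: methyllithium, [Li]C; N,N-dimethylformamide, CN(C)C=O
Why: After deprotonation of the alkyne, the 1,2-addition of MeLi takes the equatorial trajectory because the axial one is blocked by the syn-axial C1 methylene, giving equatorial CH3 and axial OH (8R), and the lithium acetylide is then formylated with DMF.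

**Step 6**
Reactants: 14 succinic anhydride
Product: 15 2,5-bis(trimethylsilyloxy)furan
Conditions: TMSCl (2.5 equiv), Et3N (2.5 equiv), ZnCl2 (cat.), MeCN, 45 °C; filter, distil
Reagents that add atoms: chlorotrimethylsilane, C[Si](C)(C)Cl
Why: Double soft enolisation and O-silylation of the anhydride gives the aromatic bis(silyl ketene acetal); no stereocentre is formed.

**Step 7**
Reactants: 13 hydroxy ynal; 15 2,5-bis(trimethylsilyloxy)furan
Product: 18 2-{[(1R,2R,4aR,8aS)-2-hydroxy-2,5,5,8a-tetramethyldecahydronaphthalen-1-yl]methyl}-3,6-dihydroxybenzaldehyde (target), via oxanorbornadiene adduct 16 (not isolated), via formylquinone 17 (not isolated)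
Conditions: 15 (2.5 equiv), PhMe, 60 °C; then THF–H2O, Na2S2O4, rt
Reagents that add atoms: 2,5-bis(trimethylsilyloxy)furan (15), C[Si](C)(C)Oc1ccc(O[Si](C)(C)C)o1
Why: Diels–Alder reaction of the very electron-rich symmetrical furan with the ynal (no regiochemical issue), collapse of the bis-ketal adduct with loss of hexamethyldisiloxane to the p-quinone, and dithionite reduction place CH2, CHO and both OH groups correctly; the four stereocentres are remote and untouched.

## Compound list

1 | nerol, (2Z)-3,7-dimethylocta-2,6-dien-1-ol | OC/C=C(/C)CCC=C(C)C | starting material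
2 | neryl bromide | BrC/C=C(/C)CCC=C(C)C | intermediate
3 | 1-(trimethylsilyl)propyne | CC#C[Si](C)(C)C | starting material
4 | 3-lithio-1-(trimethylsilyl)propyne | [Li]CC#C[Si](C)(C)C | intermediate
5 | (Z)-(6,10-dimethylundeca-5,9-dien-1-yn-1-yl)trimethylsilane | C[Si](C)(C)C#CCC/C=C(/C)CCC=C(C)C | intermediate
6 | (Z)-6,10-dimethylundeca-5,9-dien-1-yne | C#CCC/C=C(/C)CCC=C(C)C | intermediate
7 | (4aR,8aS)-5,5,8a-trimethyl-3,4,4a,5,6,7,8,8a-octahydronaphthalen-2-yl acetate | CC1(C)CCC[C@@]2(C)[C@@H]1CCC(OC(C)=O)=C2 | intermediate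
8 | propargyl bromide | C#CCBr | starting material
9 | lithium (4aR,8aS)-5,5,8a-trimethyl-3,4,4a,5,6,7,8,8a-octahydronaphthalen-2-olate | CC1(C)CCC[C@@]2(C)[C@@H]1CCC([O-])=C2.[Li+] | intermediate
10 | (1R,4aR,8aS)-5,5,8a-trimethyl-1-(prop-2-yn-1-yl)octahydronaphthalen-2(1H)-one | CC1(C)CCC[C@@]2(C)[C@@H]1CCC(=O)[C@@H]2CC#C | intermediate
11 | dilithio alkoxide/acetylide of the C8-methyl carbinol | CC1(C)CCC[C@@]2(C)[C@@H]1CC[C@@](C)([O-])[C@@H]2CC#[C-].[Li+].[Li+] | intermediate
12 | dilithium hemiaminalate (DMF adduct of 11) | CC1(C)CCC[C@@]2(C)[C@@H]1CC[C@@](C)([O-])[C@@H]2CC#CC([O-])N(C)C.[Li+].[Li+] | intermediate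
13 | 4-[(1R,2R,4aR,8aS)-2-hydroxy-2,5,5,8a-tetramethyldecahydronaphthalen-1-yl]but-2-ynal | CC1(C)CCC[C@@]2(C)[C@@H]1CC[C@@](C)(O)[C@@H]2CC#CC=O | intermediate
14 | succinic anhydride | O=C1CCC(=O)O1 | starting material
15 | 2,5-bis(trimethylsilyloxy)furan | C[Si](C)(C)Oc1ccc(O[Si](C)(C)C)o1 | intermediate
16 | 1,4-bis(trimethylsilyloxy)-7-oxanorbornadiene adduct (bridgehead diastereomers, inconsequential) | CC1(C)CCC[C@@]2(C)[C@@H]1CC[C@@](C)(O)[C@@H]2CC1=C(C=O)C2(O[Si](C)(C)C)C=CC1(O[Si](C)(C)C)O2 | intermediate
17 | 2-formyl-3-(drimanylmethyl)-1,4-benzoquinone | CC1(C)CCC[C@@]2(C)[C@@H]1CC[C@@](C)(O)[C@@H]2CC1=C(C=O)C(=O)C=CC1=O | intermediate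
18 | 2-{[(1R,2R,4aR,8aS)-2-hydroxy-2,5,5,8a-tetramethyldecahydronaphthalen-1-yl]methyl}-3,6-dihydroxybenzaldehyde | CC1(C)CCC[C@@]2(C)[C@@H]1CC[C@@](C)(O)[C@@H]2Cc1c(O)ccc(O)c1C=O | target

## Step count and risks

Total steps: 7. Longest linear sequence: 6 (steps 1, 2, 3, 4, 5, 7).

**Step 3.** A terminal alkyne is a weak terminator, so monocyclic dienes or tertiary acetates may form. The Z-to-cis fidelity may leak, and the ee is untested.

The fallback sets out from 2 and swaps the alkyne for a chelated enol terminator. The dianion of methyl acetoacetate (NaH, n-BuLi) is alkylated with 2 to give methyl (Z)-7,11-dimethyl-3-oxododeca-6,10-dienoate F1. A stoichiometric chiral BINOL mono-ether·SnCl4 Lewis-acid-assisted Brønsted acid closes both rings to methyl (4aR,8aS)-5,5,8a-trimethyl-2-oxodecahydronaphthalene-1-carboxylate F2. LiCl in wet DMSO removes the ester to give the cis-decalone F3. IBX dehydrogenation can only go towards C6–C7, because C10 is quaternary, and it gives the enone F4. This blocks C7, so LDA and 8 alkylate the cross-conjugated dienolate at C9 to give the propargyl enone F5. 1,4-Reduction with L-Selectride comes back to the route at 10.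

**Step 5.** MeLi may enolise the hindered ketone and epimerise C9, and a minor ring-flipped conformer could give the wrong face.

The fallback sets out from 10 and builds the carbinol through an epoxide. Chloromethyllithium (ICH2Cl, MeLi·LiBr, −78 °C) is a weakly basic carbenoid and adds along the same equatorial path. On warming it closes to the spiro-epoxide F6. LiEt3BH opens the CH2 terminus to give the alkynyl tertiary alcohol F7. Two equivalents of n-BuLi bring it back to the route at 11.

**Step 7.** The β-alkyl ynal may be too sluggish a dienophile. The furan may instead react at the aldehyde, and the formylquinone is fragile.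

The fallback sets out from 9 and brings in a preformed arene. Commercial 2,5-dimethoxybenzyl alcohol is ortho-lithiated as its dianion (n-BuLi) and brominated with BrCF2CF2Br to give 2-bromo-3,6-dimethoxybenzyl alcohol F8. PBr3 converts this to 2-bromo-3,6-dimethoxybenzyl bromide F9. Alkylation of 9 with it gives the benzyl ketone F10, and MeLi gives the bromo carbinol F11. n-BuLi (2 equiv) then DMF gives the target dimethyl ether F12. Oxidative demethylation with ceric ammonium nitrate comes back to the route at 17.

## Further compounds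

F1 | step 3 | methyl (Z)-7,11-dimethyl-3-oxododeca-6,10-dienoate | COC(=O)CC(=O)CC/C=C(/C)CCC=C(C)C
F2 | step 3 | methyl (4aR,8aS)-5,5,8a-trimethyl-2-oxodecahydronaphthalene-1-carboxylate (C1 labile) | CC1(C)CCC[C@@]2(C)[C@@H]1CCC(=O)C2C(=O)OC
F3 | step 3 | (4aR,8aR)-5,5,8a-trimethyloctahydronaphthalen-2(1H)-one | CC1(C)CCC[C@@]2(C)[C@@H]1CCC(=O)C2
F4 | step 3 | (4aR,8aR)-5,5,8a-trimethyl-4a,5,6,7,8,8a-hexahydronaphthalen-2(1H)-one | CC1(C)CCC[C@@]2(C)[C@@H]1C=CC(=O)C2
F5 | step 3 | (1R,4aR,8aS)-5,5,8a-trimethyl-1-(prop-2-yn-1-yl)-4a,5,6,7,8,8a-hexahydronaphthalen-2(1H)-one | CC1(C)CCC[C@@]2(C)[C@@H]1C=CC(=O)[C@@H]2CC#C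
F6 | step 5 | C8 spiro-epoxide of 10 (O axial, CH2 equatorial) | CC1(C)CCC[C@@]2(C)[C@@H]1CC[C@@]1(OC1)[C@@H]2CC#C
F7 | step 5 | (1R,2R,4aR,8aS)-2,5,5,8a-tetramethyl-1-(prop-2-yn-1-yl)decahydronaphthalen-2-ol | CC1(C)CCC[C@@]2(C)[C@@H]1CC[C@@](C)(O)[C@@H]2CC#C
F8 | step 7 | 2-bromo-3,6-dimethoxybenzyl alcohol | COc1ccc(OC)c(Br)c1CO
F9 | step 7 | 2-bromo-3,6-dimethoxybenzyl bromide | COc1ccc(OC)c(Br)c1CBr
F10 | step 7 | (1R,4aR,8aS)-1-(2-bromo-3,6-dimethoxybenzyl)-5,5,8a-trimethyloctahydronaphthalen-2(1H)-one | CC1(C)CCC[C@@]2(C)[C@@H]1CCC(=O)[C@@H]2Cc1c(OC)ccc(OC)c1Br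
F11 | step 7 | (1R,2R,4aR,8aS)-1-(2-bromo-3,6-dimethoxybenzyl)-2,5,5,8a-tetramethyldecahydronaphthalen-2-ol | CC1(C)CCC[C@@]2(C)[C@@H]1CC[C@@](C)(O)[C@@H]2Cc1c(OC)ccc(OC)c1Br
F12 | step 7 | dimethyl ether of the target | CC1(C)CCC[C@@]2(C)[C@@H]1CC[C@@](C)(O)[C@@H]2Cc1c(OC)ccc(OC)c1C=O
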